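**Retrosynthetic overview**
1. Numbering: ring C1 (C=O), C2=C3, C4 (OAc), C5 (OH); side chain C1′. The C5(OH)–C1′(OH) diol is cut back to an (E)-C5=C1′ alkene (syn-dihydroxylation anti to the C4 acetate). This leaves a 4-oxy-5-alkylidenecyclopent-2-enone.
2. That ring, the only one, is made in one operation by a [3+2] union. C1 and C5 (with C1′ and the C12 chain) come from a 1-lithio-1-carbamoyloxyallene, and C2–C3–C4 come from (E)-3-(PMBO)acrolein. The bonds formed are C1–C2 (carbonyl addition) and C4–C5 (4π closure).
3. Enabling feature: the ring atoms C5–C1(=O)–C2=C3–C4(–O) are the retron of a 2-oxido-5-oxypentadienyl cation, the cation type of the Piancatelli rearrangement. The diol carbons C5/C1′ next to C1=O are a masked allene terminus, so one C=C=C unit maps onto C1, C5 and C1′.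
4. Absolute configuration: C4 is fixed by an enantioconvergent lipase acetylation/Mitsunobu inversion that also installs the natural acetate. C5 and C1′ are then relayed from C4 and from the alkene geometry.
5. Fragments: the allene comes from 1-tetradecyne, formaldehyde and i-Pr2NCOCl; the three-carbon unit comes from sodium malondialdehyde enolate and PMBCl.

Key step: step 5

Assumption: sodium 3-oxoprop-1-en-1-olate 6 is taken as a purchasable salt (otherwise one hydrolysis from 1,1,3,3-tetramethoxypropane); racemic compounds are drawn without a stereo mark at the racemic element (allene axis, C4).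

Step 1
Reactants: 1 1-tetradecyne; 2 paraformaldehyde
Product: 3 pentadec-2-yn-1-ol
Conditions: n-BuLi, THF, −78 °C; (CH2O)n, −78 °C to rt; H2O
Reagents that add atoms: none
Why: Addition of the lithium acetylide to formaldehyde (acetylide hydroxymethylation) is a standard one-carbon homologation and creates no stereocentre.

Step 2
Reactants: 3 pentadec-2-yn-1-ol
Product: 4 pentadec-2-yn-1-yl N,N-diisopropylcarbamate
Conditions: NaH, THF, 0 °C; i-Pr2NCOCl, reflux
Reagents that add atoms: N,N-diisopropylcarbamoyl chloride, CC(C)N(C(C)C)C(=O)Cl
Why: O-Carbamoylation of the sodium alkoxide gives the base-stable, lithium-directing carbamate that later acts as migrating group and leaving group, and no stereocentre is formed.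

Step 3
Reactants: 4 pentadec-2-yn-1-yl N,N-diisopropylcarbamate
Product: 5 rac-pentadeca-1,2-dien-1-yl N,N-diisopropylcarbamate
Conditions: n-BuLi, TMEDA, Et2O, −78 °C; MeOH, −78 °C
Reagents that add atoms: none
Why: Carbamate-directed lithiation gives a propargyl/allenyl anion whose kinetic γ-protonation (propargyl-to-allenyl isomerisation, as used for 3-substituted alkoxyallenes) should give the 1,3-disubstituted allene as a racemate of its axis, while α-protonated material is simply recovered 4.

Step 4
Reactants: 6 sodium (E)-3-oxoprop-1-en-1-olate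
Product: 7 (E)-3-[(4-methoxybenzyl)oxy]prop-2-enal
Conditions: PMBCl, NaI (cat.), DMSO, rt
Reagents that add atoms: 4-methoxybenzyl chloride, COc1ccc(CCl)cc1
Why: Williamson-type O-alkylation of the ambident vinylogous carboxylate in a dipolar aprotic solvent should give the 3-alkoxyacrolein with the E geometry of the W-shaped enolate retained.

Step 5
Reactants: 5 rac-pentadeca-1,2-dien-1-yl N,N-diisopropylcarbamate; 7 (E)-3-[(4-methoxybenzyl)oxy]prop-2-enal
Product: 11 rac-(5Z)-4-[(4-methoxybenzyl)oxy]-5-tridecylidenecyclopent-2-en-1-one, via lithioallenyl carbamate 8 (not isolated), via lithium alkoxide adduct 9 (not isolated), via lithium allenolate 10 (not isolated)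
Conditions: n-BuLi, TMEDA, THF, −78 °C; 7, −78 °C to rt; H2O
Reagents that add atoms: none
Why: Proposed new method: n-BuLi/TMEDA removes the allenic α-proton of 5, the hard lithioallene 8 adds 1,2 to the aldehyde of 7 (first new bond, C1–C2), and alkoxide 9 takes over the carbamoyl group through a five-membered tetrahedral intermediate, which unmasks allenolate 10 and turns the carbinol oxygen into a leaving group. Expulsion of lithium diisopropylcarbamate, pushed by the allenolate and pulled by the PMBO donor, should give a 2-oxido-5-alkoxypentadienyl cation that closes by a thermally allowed conrotatory 4π electrocyclisation between the central allene carbon and the oxocarbenium carbon (second new bond, C4–C5; formally a 5-endo-trig attack of the allenolate carbon), delivering the enone and the exocyclic alkene directly. The closest known reaction types are the cyclopentannulation of lithiated allenyl carbamates with simple enals by the same carbamoyl shift/4π sequence, the allenyl ether Nazarov cyclisation, and the Piancatelli rearrangement, whose cyclising cation carries the same two oxygen substituents; new here is the β-alkoxy enal (a vinylogous formate) as three-carbon partner. The only new stereocentre, C4, is set by the sense of conrotation, which the allene axis dictates because the C12 chain turns outward, away from the incoming terminus (hence the Z alkene); since 5 is racemic, 11 is racemic and the absolute configuration is fixed in step 8. The step needs 1,2- over 1,4-addition, secured by the lithium reagent at −78 °C and by the donor oxygen that deactivates the β-carbon, and it needs C- over O-closure, secured because O-closure gives only a reversibly ionising mixed acetal whereas C–C closure is irreversible; the E enol ether places OPMB on the outside of the U-shaped cation, so the termini can meet.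

Step 6
Reactants: 11 rac-(5Z)-4-[(4-methoxybenzyl)oxy]-5-tridecylidenecyclopent-2-en-1-one
Product: 12 rac-(5E)-4-[(4-methoxybenzyl)oxy]-5-tridecylidenecyclopent-2-en-1-one
Conditions: I2 (cat.), CH2Cl2, visible light, rt
Reagents that add atoms: none
Why: Reversible addition of iodine atoms at C1′ (iodine-catalysed Z-to-E alkene isomerisation) lets the exocyclic bond rotate and should funnel the material to the thermodynamically preferred E isomer, in which the chain avoids the carbonyl oxygen, without touching C4.

Step 7
Reactants: 12 rac-(5E)-4-[(4-methoxybenzyl)oxy]-5-tridecylidenecyclopent-2-en-1-one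
Product: 13 rac-(5E)-4-hydroxy-5-tridecylidenecyclopent-2-en-1-one
Conditions: DDQ, CH2Cl2/pH 7 buffer, 0 °C
Reagents that add atoms: none
Why: Oxidative PMB ether cleavage with DDQ (hydride abstraction at the electron-rich benzylic carbon, then hydrolysis) is neutral and should leave the electron-poor cross-conjugated dienone untouched.

Step 8
Reactants: 13 rac-(5E)-4-hydroxy-5-tridecylidenecyclopent-2-en-1-one
Product: 15 (1R,5E)-4-oxo-5-tridecylidenecyclopent-2-en-1-yl acetate, via unreacted (4S)-alcohol 14 (not isolated)
Conditions: Novozym 435 (immobilised Candida antarctica lipase B), vinyl acetate, MTBE, 30 °C, stopped when the fast enantiomer is consumed; filter, concentrate; AcOH, PPh3, DIAD, toluene, 0 °C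
Reagents that add atoms: vinyl acetate, C=COC(C)=O; acetic acid, CC(=O)O
Why: Lipase-catalysed transesterification (kinetic resolution) should acetylate the (4R)-alcohol, whose large alkylidene-bearing C5 side and small C3H= side fit the empirical size model for fast-reacting secondary alcohols, and the Mitsunobu reaction then converts the remaining (4S)-alcohol 14 into the same acetate by SN2 inversion, so C4 becomes R from both halves of the racemate.

Step 9
Reactants: 15 (1R,5E)-4-oxo-5-tridecylidenecyclopent-2-en-1-yl acetate
Product: 16 (1R,5S)-5-hydroxy-5-[(1S)-1-hydroxytridecyl]-4-oxocyclopent-2-en-1-yl acetate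
Conditions: K2OsO4·2H2O (cat.), NMO, citric acid, t-BuOH/H2O, rt
Reagents that add atoms: N-methylmorpholine N-oxide, C[N+]1([O-])CCOCC1; water, O (both oxygens are passed on through OsO4, O=[Os](=O)(=O)=O)
Why: Upjohn-type catalytic syn-dihydroxylation should pick the more electron-rich trisubstituted exocyclic C5=C1′ bond over the ring CH=CH bond and add from the face opposite the C4 acetate, so the E geometry translates into the (5S,1′S) diol with C5–OH trans to C4–OAc, while the acidic buffer suppresses acetyl migration.

**Compound list**
1 | 1-tetradecyne | CCCCCCCCCCCCC#C | starting material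
2 | paraformaldehyde (drawn as formaldehyde) | C=O | starting material
3 | pentadec-2-yn-1-ol | CCCCCCCCCCCCC#CCO | intermediate
4 | pentadec-2-yn-1-yl N,N-diisopropylcarbamate | CCCCCCCCCCCCC#CCOC(=O)N(C(C)C)C(C)C | intermediate
5 | rac-pentadeca-1,2-dien-1-yl N,N-diisopropylcarbamate | CCCCCCCCCCCCC=C=COC(=O)N(C(C)C)C(C)C | intermediate
6 | sodium (E)-3-oxoprop-1-en-1-olate | [Na+].[O-]/C=C/C=O | starting material
7 | (E)-3-[(4-methoxybenzyl)oxy]prop-2-enal | COc1ccc(CO/C=C/C=O)cc1 | intermediate
8 | rac-1-lithiopentadeca-1,2-dien-1-yl N,N-diisopropylcarbamate | CCCCCCCCCCCCC=C=C([Li])OC(=O)N(C(C)C)C(C)C | intermediate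
9 | lithium (1E)-4-[(diisopropylcarbamoyl)oxy]-1-[(4-methoxybenzyl)oxy]octadeca-1,4,5-trien-3-olate (racemic, diastereomer mixture) | CCCCCCCCCCCCC=C=C(OC(=O)N(C(C)C)C(C)C)C([O-])/C=C/OCc1ccc(OC)cc1.[Li+] | intermediate
10 | lithium (1E)-3-[(diisopropylcarbamoyl)oxy]-1-[(4-methoxybenzyl)oxy]octadeca-1,4,5-trien-4-olate (racemic, diastereomer mixture) | CCCCCCCCCCCCC=C=C([O-])C(OC(=O)N(C(C)C)C(C)C)/C=C/OCc1ccc(OC)cc1.[Li+] | intermediate
11 | rac-(5Z)-4-[(4-methoxybenzyl)oxy]-5-tridecylidenecyclopent-2-en-1-one | CCCCCCCCCCCC/C=C1\C(=O)C=CC1OCc2ccc(OC)cc2 | intermediate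
12 | rac-(5E)-4-[(4-methoxybenzyl)oxy]-5-tridecylidenecyclopent-2-en-1-one | CCCCCCCCCCCC/C=C1/C(=O)C=CC1OCc2ccc(OC)cc2 | intermediate
13 | rac-(5E)-4-hydroxy-5-tridecylidenecyclopent-2-en-1-one | CCCCCCCCCCCC/C=C1/C(=O)C=CC1O | intermediate
14 | (4S,5E)-4-hydroxy-5-tridecylidenecyclopent-2-en-1-one | CCCCCCCCCCCC/C=C1/C(=O)C=C[C@@H]1O | intermediate
15 | (1R,5E)-4-oxo-5-tridecylidenecyclopent-2-en-1-yl acetate | CCCCCCCCCCCC/C=C1/C(=O)C=C[C@H]1OC(C)=O | intermediate
16 | (1R,5S)-5-hydroxy-5-[(1S)-1-hydroxytridecyl]-4-oxocyclopent-2-en-1-yl acetate | CCCCCCCCCCCC[C@H](O)[C@@]1(O)C(=O)C=C[C@H]1OC(C)=O | target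

Total steps: 9. Longest linear sequence: 8 (steps 1, 2, 3, 5, 6, 7, 8, 9).

**Steps most likely to fail**

Step 5. Possible failures are ionisation from an extended conformer with loss of the enol ether as an open-chain dienal, persistent O-closure of the zwitterion, or incomplete carbamoyl transfer.
- The fallback is the ketone-level allenyl ether Nazarov cyclopentannulation, which is known chemistry and forms the same two ring bonds. It sets out from 3 and 7 and comes back at 11.
- From 3, MOMCl/i-Pr2NEt gives 1-(methoxymethoxy)pentadec-2-yne F1. n-BuLi then MeOH at −78 °C gives rac-1-(methoxymethoxy)pentadeca-1,2-diene F2.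
- From 7, Pinnick oxidation gives (E)-3-[(4-methoxybenzyl)oxy]acrylic acid F3. EDC/morpholine gives (E)-3-[(4-methoxybenzyl)oxy]-1-(morpholin-4-yl)prop-2-en-1-one F4.
- F2 is α-lithiated with n-BuLi and added to F4 at −78 °C. A mildly acidic quench triggers the Nazarov closure with loss of the MOM group to give rac-(5Z)-2-hydroxy-4-[(4-methoxybenzyl)oxy]-5-tridecylidenecyclopent-2-en-1-one F5.
- PhNTf2/Et3N gives the C2 enol triflate of F5, F6. Pd(OAc)2/PPh3, HCO2H and n-Bu3N reduce C–OTf to C–H and give 11.

Step 8. Possible failures are insufficient discrimination of the enantiomers by the enzyme at the hindered carbinol, or allylic scrambling during the Mitsunobu inversion.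
- The fallback replaces acyl transfer by palladium-catalysed allylic substitution. It sets out from 13 and comes back at 15.
- Boc2O/DMAP gives rac-tert-butyl (5E)-4-oxo-5-tridecylidenecyclopent-2-en-1-yl carbonate F7.
- Pd2(dba)3·CHCl3 is used with the enantiomer of the DACH-phenyl bisphosphine ligand that ionises the (R)-carbonate faster, together with AcOH in CH2Cl2. This gives 15 by kinetic resolution with net retention (double inversion), and the slow carbonate is separated.

Step 9. Possible failures are competing osmylation of the ring C2=C3 bond, over-oxidation, or acetyl migration to C1′–OH.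
- The fallback masks the ring enone before the oxidation. It sets out from 15 and comes back at 16.
- PhSH with Et3N (cat.) in CH2Cl2 at −20 °C adds at ring C3, the site at which cross-conjugated cyclopentenones take up thiols, anti to the acetate. This gives the 3-(phenylsulfanyl) adduct of 15, F8.
- K2OsO4·2H2O (cat.) with excess NMO dihydroxylates the only remaining alkene and oxidises sulfur to give the diol sulfone F9.
- DBU at 0 °C expels benzenesulfinate (E1cB), restores C2=C3 and gives 16.

**Further compounds**
F1 | step 5 | 1-(methoxymethoxy)pentadec-2-yne | CCCCCCCCCCCCC#CCOCOC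
F2 | step 5 | rac-1-(methoxymethoxy)pentadeca-1,2-diene | CCCCCCCCCCCCC=C=COCOC
F3 | step 5 | (E)-3-[(4-methoxybenzyl)oxy]acrylic acid | COc1ccc(CO/C=C/C(=O)O)cc1
F4 | step 5 | (E)-3-[(4-methoxybenzyl)oxy]-1-(morpholin-4-yl)prop-2-en-1-one | COc1ccc(CO/C=C/C(=O)N2CCOCC2)cc1
F5 | step 5 | rac-(5Z)-2-hydroxy-4-[(4-methoxybenzyl)oxy]-5-tridecylidenecyclopent-2-en-1-one | CCCCCCCCCCCC/C=C1\C(=O)C(O)=CC1OCc2ccc(OC)cc2
F6 | step 5 | rac-(4Z)-3-[(4-methoxybenzyl)oxy]-5-oxo-4-tridecylidenecyclopent-1-en-1-yl trifluoromethanesulfonate | CCCCCCCCCCCC/C=C1\C(=O)C(OS(=O)(=O)C(F)(F)F)=CC1OCc2ccc(OC)cc2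
F7 | step 8 | rac-tert-butyl (5E)-4-oxo-5-tridecylidenecyclopent-2-en-1-yl carbonate | CCCCCCCCCCCC/C=C1/C(=O)C=CC1OC(=O)OC(C)(C)C
F8 | step 9 | 3-(phenylsulfanyl) adduct of 15 (SPh at ring C3 trans to the C4 acetate, E alkylidene kept) | CCCCCCCCCCCC/C=C1/C(=O)C[C@H](Sc2ccccc2)[C@H]1OC(C)=O
F9 | step 9 | 2,3-dihydro-3-(phenylsulfonyl) derivative of 16 (sulfonyl at ring C3 trans to the C4 acetate) | CCCCCCCCCCCC[C@H](O)[C@@]1(O)C(=O)C[C@H](S(=O)(=O)c2ccccc2)[C@H]1OC(C)=O
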